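The reading comes at 50 min, so I asked how many chains stand by then and how much G they have made.

the same everywhere: D 0.5 mol%; time 50 min
- winter: E 0.047 M
- midnight: E 0.10 M

    E + D → Z + G (k1 = 0.837 M⁻¹ min⁻¹)
    E + Z → G + Z, rate k2*[Z]*[E] (k2 = 91.4 M⁻¹ min⁻¹)
    2 D → D2 (k3 = 3330 M⁻¹ min⁻¹)
    E → X (k4 = 6.00 × 10⁻⁴ min⁻¹)

- a doubled species enters its step squared and goes two at a time
- the average divides the monomer in chains by the number of chains begun, living and dead together
- run time (winter): 50 min

* which of the two ends with the longer chains by the average number of monomer units in a chain (chains begun, living or dead) ("neither" if they lie within 10%) (winter / midnight / neither)
* average number of monomer units in a chain (chains begun, living or dead) at the end, winter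
* average number of monomer units in a chain (chains begun, living or dead) at the end, midnight

D can pair off or begin a chain. With E held near its charge, which makes initiation pseudo-first-order in D, the two paths fold into one number S: twice the pairing constant times the loading, over the initiation constant, 39.8. It says how much faster D pairs off than it begins chains at the charge. Pairing outruns initiation, and with E held at its charge the part of D that begins chains is the logarithm of one plus S, over S, 9.32%. The loading is tied to E, so winter and midnight share this S and the same chain share, the chains begun per E charged, 0.0466%; Z is lost in no step.

One number was not enough, because equal shares cannot separate the flasks. Length is the G share over the chain share, and E feeds G at 0.00200 min⁻¹ in winter and 0.00426 min⁻¹ at midnight, against 6.00 × 10⁻⁴ min⁻¹ lost to X. With every chain standing from the first minute, I reckoned 201 for winter and 406 for midnight, twice as long. But the time of D by initiation alone, with E at its charge, is 25.4 min in winter and 11.9 min at midnight, so I held both figures too high, winter's more.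

The forecast said midnight, with 170 (155 to 185) for winter and 370 (335 to 405) for midnight, lower than mine, holding that “only roughly 9% of D begins chains”.

The flasks gave 173 in winter and 372 at midnight, so midnight has the longer chains, inside the forecast's ranges and below my figures.

At midnight, Z read at the end was 0.0461% of the E charged, beside the chain share of 0.0466%. Left until 3.0 h, the midnight flask keeps that share, and the same reckoning gives 1100. That flask gave 1080, with G at 49.9% of the E charged at 3.0 h, and my figure stood 1.85% above it there, against 9.03% above the midnight result at 50 min.

The numbers are invented.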